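The earlier runs and the new flask stem from a simulated flask with constants of no real substance, and the scatter is random.

We follow the larch flask to its asked time.

common to all: first end groups 0.20 M; second end groups 0.196 M
- larch: protic impurity 0.020 M; the very flask that is asked about, followed so far
- birch: protic impurity 0.040 M; run made earlier
- flask: protic impurity 0.0200 M; time 20 min

| run | time / min | links / % | first end groups / % |
|---|---|---|---|
| larch | 1.50 | 52 | 38 |
| larch | 3.00 | 68 | 27 |
| larch | 5.00 | 74 | 17 |
| larch | 6.00 | 77 | 15 |
| larch | 8.00 | 80 | 14 |
| larch | 10.0 | 78 | 13 |
| birch | 1.33 | 50 | 37 |
| birch | 4.00 | 67 | 14 |
| birch | 8.00 | 76 | 8 |
| birch | 10.0 | 75 | 6 |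
| birch | 15.0 | 75 | 5 |
| birch | 20.0 | 76 | 3 |

(scatter of a reading: 2 percentage points)

1. average number of monomer units in a chain (unreacted monomers counted as chains of one) at 20 min
2. part of the first end groups that has reacted at 20 min

- each molecule carries two end groups: a chain counts once for every two ends that are left, dead ends included; the units are half of the end groups of the two monomers charged

One comparison looks wrong at first. At 10.0 min, larch has 13 % of its first end groups left and 78 % links, while birch has 6 % left and 75 % links. The birch readings stand lower in first end groups, yet also lower in links, though the links differ by little more than the scatter of a reading.

A link takes one first end group, so the part reacted minus the links counts first end groups lost elsewhere. These readings give 9 percentage points for larch and 19 points for birch. We compare them with the dead-end share, the protic impurity charged over the first end groups charged: 10.0 % for larch and 20.0 % for birch. So we reckon links as the part reacted minus this share. Chains are then monomer units minus links, with units at 99.0 % of the first end groups charged.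

The forecast gives 91 % reacted and an average chain of 5.4, reading the late slowing as “some activity seems to fade”. From that reacted part, our share gives 81.0 % links and a chain of 5.50, slightly above the forecast's figure.

At 20 min the flask gives 90.9 % reacted and a chain of 5.51, with 81.0 % links; the share puts links at 80.9 %.

    first end groups + second end groups → links + by-product (k = 0.0800 /M/s)
    second end groups → decomposed reagent (k = 0.00120 /s)
    first end groups + protic impurity → quenched substrate (k = 0.110 /M/s)

By 20 min the flask has nearly come to rest. Of their own charges, 0.872 % of the second end groups, the limiting reagent, and 1.07 % of the protic impurity remain. At 200 min, both stand at 0 %, the part reacted is 91.5 %, links are 81.5 % and the chain is 5.66, while 8.50 % of the first end groups are still there.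

In the neighbour flask with 0.078 M of second end groups, the share is still 10.0 %, so the part reacted should stand that far above links. That neighbour flask gives 45.4 % reacted and 35.4 % links, a difference of 10 points, with a chain of 2.04.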